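**Plan**

Numbering: chromene O1, C2(Me)2, C3=C4, C4a, C5–C8, C8a. Ring A is the 2-hydroxy-4,6-dimethoxyphenyl ring, ring B the benzo ring, ring C the pyran ring.
1. Retrosynthesis: first the benzyl and one ring-A methyl ether are removed. Ring C is then opened at O1–C2 to an ortho-prenylphenol. Ring B is cut at C4a–C5 and C8–C8a into a 6-aroyl-4-benzyloxy-2-pyrone and a prenyl siloxyalkyne, with CO2 returned to the pyrone. The ketone–ring A bond is cut last.
2. Enabling feature: on ring B the aroyl group at C5 is meta to both oxygens (C7, C8a) and ortho to the C4a side chain. This maps onto a 2-pyrone with the aroyl on C6 and the alkoxy on C4; the ynol ether supplies C8a with its oxygen and C4a with its chain, and the lactone carbon leaves as CO2.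
3. Forward: ring A is bought as 1,3,5-trimethoxybenzene and joined to the pyrone aldehyde. Ring B is made in the pyrone/siloxyalkyne cycloaddition–decarboxylation. Ring C is closed last by DDQ oxidative cyclisation, and BCl3 then frees the two phenols.
4. Stereochemistry: the target has no stereocentre, and the cis C3=C4 alkene is fixed by ring C. The carbinol centre of step 3 and the bridgeheads of step 6 are transient and racemic.

Key step: step 6

Remark: benzyl is kept on the ring-B oxygen because BCl3 can remove it in the same operation as the chelation-directed ring-A demethylation; methyl 3-(benzyloxy)-5-hydroxybenzoate, used only in a fallback, is taken to be commercial.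

**Route**

Step 1
Reactants: 1 4-hydroxy-6-methyl-2H-pyran-2-one
Product: 2 4-(benzyloxy)-6-methyl-2H-pyran-2-one
Conditions: BnOH, PPh3, DIAD, THF, 0 °C to rt
Reagents that add atoms: benzyl alcohol, OCc1ccccc1
Why: Mitsunobu reaction: the acidic 4-hydroxyl of vinylogous acid 1 is alkylated on oxygen by the benzyloxyphosphonium ion, which avoids the C3-benzylation that accompanies base/halide alkylation of this pyrone.

Step 2
Reactants: 2 4-(benzyloxy)-6-methyl-2H-pyran-2-one
Product: 3 4-(benzyloxy)-2-oxo-2H-pyran-6-carbaldehyde
Conditions: SeO2, 1,4-dioxane, 160 °C (sealed tube)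
Reagents that add atoms: selenium dioxide, O=[Se]=O
Why: Riley oxidation: SeO2 oxidises the allylic 6-methyl group of 4-alkoxy-6-methyl-2-pyrones to the aldehyde by an ene reaction and [2,3]-sigmatropic shift, while the pyrone ring and the unactivated benzyl ether methylene are expected to survive.

Step 3
Reactants: 3 4-(benzyloxy)-2-oxo-2H-pyran-6-carbaldehyde; 4 1,3,5-trimethoxybenzene
Product: 6 racemic 4-(benzyloxy)-6-[hydroxy(2,4,6-trimethoxyphenyl)methyl]-2H-pyran-2-one, via 2,4,6-trimethoxyphenyllithium 5 (not isolated)
Conditions: 4, n-BuLi, THF, 0 °C to rt; then 3, THF, −78 °C; aq NH4Cl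
Reagents that add atoms: none
Why: Directed ortho-lithiation of 4 between two methoxy groups gives 5, whose 1,2-addition to the non-enolisable aldehyde at −78 °C should outpace attack on the vinylogous carbonate lactone; the carbinol centre is formed as a racemate and is destroyed in step 4.

Step 4
Reactants: 6 racemic 4-(benzyloxy)-6-[hydroxy(2,4,6-trimethoxyphenyl)methyl]-2H-pyran-2-one
Product: 7 4-(benzyloxy)-6-(2,4,6-trimethoxybenzoyl)-2H-pyran-2-one
Conditions: Dess–Martin periodinane, pyridine, CH2Cl2, 0 °C to rt
Reagents that add atoms: none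
Why: Dess–Martin oxidation converts the secondary allylic/benzylic carbinol into the ketone under near-neutral, pyridine-buffered conditions that spare the pyrone and avoid acid-promoted ionisation next to the electron-rich ring.

Step 5
Reactants: 8 ethyl 4-methylpent-3-enoate
Product: 11 triisopropyl[(5-methylhex-4-en-1-yn-1-yl)oxy]silane, via lithium dibromoenolate 9 (not isolated), via lithium ynolate 10 (not isolated)
Conditions: CH2Br2, lithium 2,2,6,6-tetramethylpiperidide (LiTMP), THF, −78 °C; 8; LiN(SiMe3)2; n-BuLi, −78 °C to rt; then TIPSOTf, −78 to 0 °C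
Reagents that add atoms: dibromomethane, BrCBr; triisopropylsilyl trifluoromethanesulfonate, CC(C)[Si](OS(=O)(=O)C(F)(F)F)(C(C)C)C(C)C
Why: Kowalski ester homologation: LiCHBr2 adds to the ester, the dibromoketone enolate 9 undergoes bromine–lithium exchange and carbenoid 1,2-shift to ynolate 10, and the bulky silyl triflate then silylates 10 on oxygen to give the ynol silyl ether.

Step 6
Reactants: 7 4-(benzyloxy)-6-(2,4,6-trimethoxybenzoyl)-2H-pyran-2-one; 11 triisopropyl[(5-methylhex-4-en-1-yn-1-yl)oxy]silane
Product: 13 [5-(benzyloxy)-2-(3-methylbut-2-en-1-yl)-3-(triisopropylsilyloxy)phenyl](2,4,6-trimethoxyphenyl)methanone, via bridged lactone 12 (not isolated)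
Conditions: 11 (1.5 equiv), AgNTf2 (20 mol %), 4 Å MS, CH2Cl2, 0 °C to rt, then 40 °C
Reagents that add atoms: none
Why: Proposed new method: AgNTf2 is expected to bind the lactone carbonyl of 7, the most basic oxygen because the 4-benzyloxy group feeds electron density into it, and the pyrylium-like complex is attacked at C6 by the nucleophilic, prenyl-bearing carbon of ynol ether 11; the silyl ketenium carbon so formed is captured by C3, the nucleophilic end of the O4 enol ether, which completes an asynchronous inverse-electron-demand (4+2) addition across C3 and C6 to give bridged lactone 12. Retro-(4+2) loss of CO2 from 12 then aromatises the new ring, so ring B is closed by an intermolecular (4+2) cycloaddition followed by cycloreversion, both ring bonds (the future C4a–C5 and C8–C8a) arising in the addition. The closest known reaction types are the AgNTf2-promoted benzannulation of siloxyalkynes with ester-activated 2-pyrones and the inverse-demand Diels–Alder/decarboxylation of electron-poor 2-pyrones with ynamines; a 4-alkoxy-6-aroyl-2-pyrone, a donor-substituted diene with only a ketone as acceptor, lies outside the substrates shown for either. No stereocentre results, because the two bridgehead centres of racemic 12 are erased when CO2 leaves. The step needs regioselectivity (prenyl carbon to C6, siloxy carbon to C3) and periselectivity over (2+2) addition at the C5=C6 enone or the ketone; the first follows from the matched polarisation of lactone and ynol ether reinforced by the benzyloxy donor that makes C3 nucleophilic, the second from the ring oxygen that makes C5 an electron-rich enol ester carbon and from the two ortho methoxy groups that shield the ketone from silver and from the alkyne.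

Step 7
Reactants: 13 [5-(benzyloxy)-2-(3-methylbut-2-en-1-yl)-3-(triisopropylsilyloxy)phenyl](2,4,6-trimethoxyphenyl)methanone
Product: 14 [5-(benzyloxy)-3-hydroxy-2-(3-methylbut-2-en-1-yl)phenyl](2,4,6-trimethoxyphenyl)methanone
Conditions: TBAF, AcOH, THF, 0 °C
Reagents that add atoms: none
Why: Fluoride-mediated desilylation: acetic acid-buffered TBAF cleaves the aryl silyl ether selectively and keeps the liberated phenoxide from side reactions, leaving the benzyl and methyl ethers, the ketone and the prenyl group untouched.

Step 8
Reactants: 14 [5-(benzyloxy)-3-hydroxy-2-(3-methylbut-2-en-1-yl)phenyl](2,4,6-trimethoxyphenyl)methanone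
Product: 15 [7-(benzyloxy)-2,2-dimethyl-2H-chromen-5-yl](2,4,6-trimethoxyphenyl)methanone
Conditions: DDQ, benzene, 80 °C
Reagents that add atoms: none
Why: DDQ oxidative cyclisation of an ortho-prenylphenol: hydride abstraction from the benzylic/allylic CH2, activated by the ortho hydroxyl and para benzyloxy groups, gives an ortho-quinone methide that closes ring C by oxa-6π electrocyclisation, which also fixes the cis C3=C4 alkene.

Step 9
Reactants: 15 [7-(benzyloxy)-2,2-dimethyl-2H-chromen-5-yl](2,4,6-trimethoxyphenyl)methanone
Product: 16 (2-hydroxy-4,6-dimethoxyphenyl)(7-hydroxy-2,2-dimethyl-2H-chromen-5-yl)methanone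
Conditions: BCl3, C6HMe5, CH2Cl2, −78 to 0 °C; then H2O
Reagents that add atoms: none
Why: Lewis acid ether cleavage: BCl3 removes the benzyl group (cation trapped by pentamethylbenzene) and, through a six-membered chelate with the ketone, exactly one ortho methyl ether of ring A, the chelated boron phenoxide deactivating the carbonyl towards a second demethylation while the para methoxy group and, at low temperature, the chromene ether are left intact.

**Compound list**

1 | 4-hydroxy-6-methyl-2H-pyran-2-one | Cc1cc(O)cc(=O)o1 | starting material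
2 | 4-(benzyloxy)-6-methyl-2H-pyran-2-one | Cc1cc(OCc2ccccc2)cc(=O)o1 | intermediate
3 | 4-(benzyloxy)-2-oxo-2H-pyran-6-carbaldehyde | O=CC1=CC(OCc2ccccc2)=CC(=O)O1 | intermediate
4 | 1,3,5-trimethoxybenzene | COc1cc(OC)cc(OC)c1 | starting material
5 | 2,4,6-trimethoxyphenyllithium (formed in the flask, not isolated) | [Li]c1c(OC)cc(OC)cc1OC | intermediate
6 | 4-(benzyloxy)-6-[hydroxy(2,4,6-trimethoxyphenyl)methyl]-2H-pyran-2-one (racemic) | COc1cc(OC)c(C(O)C2=CC(OCc3ccccc3)=CC(=O)O2)c(OC)c1 | intermediate
7 | 4-(benzyloxy)-6-(2,4,6-trimethoxybenzoyl)-2H-pyran-2-one | O=C1C=C(OCc2ccccc2)C=C(C(=O)c2c(OC)cc(OC)cc2OC)O1 | intermediate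
8 | ethyl 4-methylpent-3-enoate | CCOC(=O)CC=C(C)C | starting material
9 | lithium 1,1-dibromo-5-methylhexa-1,4-dien-2-olate (formed in the flask, not isolated) | [Li+].[O-]C(=C(Br)Br)CC=C(C)C | intermediate
10 | lithium 5-methylhex-4-en-1-yn-1-olate (formed in the flask, not isolated) | [Li+].[O-]C#CCC=C(C)C | intermediate
11 | triisopropyl[(5-methylhex-4-en-1-yn-1-yl)oxy]silane | CC(C)=CCC#CO[Si](C(C)C)(C(C)C)C(C)C | intermediate
12 | 8-(benzyloxy)-6-(3-methylbut-2-en-1-yl)-1-(2,4,6-trimethoxybenzoyl)-5-(triisopropylsilyloxy)-2-oxabicyclo[2.2.2]octa-5,7-dien-3-one (racemic, bridgeheads tied by the bicycle; formed in the flask, not isolated) | O=C1OC2(C(=O)c3c(OC)cc(OC)cc3OC)C=C(OCc3ccccc3)C1C(O[Si](C(C)C)(C(C)C)C(C)C)=C2CC=C(C)C | intermediate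
13 | [5-(benzyloxy)-2-(3-methylbut-2-en-1-yl)-3-(triisopropylsilyloxy)phenyl](2,4,6-trimethoxyphenyl)methanone | COc1cc(OC)c(C(=O)c2cc(OCc3ccccc3)cc(O[Si](C(C)C)(C(C)C)C(C)C)c2CC=C(C)C)c(OC)c1 | intermediate
14 | [5-(benzyloxy)-3-hydroxy-2-(3-methylbut-2-en-1-yl)phenyl](2,4,6-trimethoxyphenyl)methanone | COc1cc(OC)c(C(=O)c2cc(OCc3ccccc3)cc(O)c2CC=C(C)C)c(OC)c1 | intermediate
15 | [7-(benzyloxy)-2,2-dimethyl-2H-chromen-5-yl](2,4,6-trimethoxyphenyl)methanone | COc1cc(OC)c(C(=O)c2cc(OCc3ccccc3)cc3OC(C)(C)C=Cc23)c(OC)c1 | intermediate
16 | (2-hydroxy-4,6-dimethoxyphenyl)(7-hydroxy-2,2-dimethyl-2H-chromen-5-yl)methanone | COc1cc(O)c(C(=O)c2cc(O)cc3c2C=CC(C)(C)O3)c(OC)c1 | target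

**Step count**

Total: 9 steps. Longest linear sequence: 8 steps (steps 1, 2, 3, 4, 6, 7, 8, 9 from 1); step 5 is a one-step branch to the siloxyalkyne.

**Steps most likely to fail**

Step 6. The donor-substituted pyrone may not engage the ynol ether at all. The alkyne may instead add in a (2+2) sense to the C5=C6 enone, or the silyl ketenium may be hydrolysed before ring closure. The fallback builds rings B and C by established aromatic chemistry; it sets out from 4 (as aryllithium 5) and returns at 15, so step 8 is bypassed as well.
- Commercial methyl 3-(benzyloxy)-5-hydroxybenzoate would be O-alkylated with 3-chloro-3-methylbut-1-yne (K2CO3, KI, acetone, reflux; Williamson-type etherification) to methyl 3-(benzyloxy)-5-[(2-methylbut-3-yn-2-yl)oxy]benzoate F1.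
- Heating F1 in N,N-diethylaniline at about 190 °C should bring about the aryl propargyl ether Claisen rearrangement, 1,5-hydrogen shift and oxa-6π electrocyclisation to methyl 7-(benzyloxy)-2,2-dimethyl-2H-chromene-5-carboxylate F2. Migration to the carbon ortho to the ester and para to the benzyloxy group is the sense both meta substituents favour; any regioisomer would be removed by chromatography.
- F2 would be converted with MeNH(OMe)·HCl and i-PrMgCl (THF, −20 °C) into 7-(benzyloxy)-N-methoxy-N,2,2-trimethyl-2H-chromene-5-carboxamide F3.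
- Addition of 5 (from 4 and n-BuLi, THF, −78 to 0 °C; Weinreb ketone synthesis) would give 15.

Step 2. At the temperature the Riley oxidation needs, the benzyl protecting group may be lost oxidatively, or oxidation of the methyl group may stall or overrun. The fallback sets out from 2 and returns at 3, replacing direct C–H oxidation by anion hydroxylation and alcohol oxidation.
- Lateral deprotonation of the 6-methyl group with LiN(SiMe3)2 (THF, −78 °C) would give lithium 4-(benzyloxy)-6-methylidene-6H-pyran-2-olate F4.
- Hydroxylation at the exocyclic carbon with 2-(phenylsulfonyl)-3-phenyloxaziridine would give 4-(benzyloxy)-6-(hydroxymethyl)-2H-pyran-2-one F5.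
- MnO2 (CH2Cl2, rt) would oxidise this allylic-type alcohol to 3.

Step 5. The doubly activated α-position of the β,γ-unsaturated ester may be deprotonated in competition with carbonyl addition of LiCHBr2, and the skipped enyne may isomerise under the excess base. The fallback sets out from 8 and returns at 10, reaching the ynolate by acetylide oxidation instead of carbenoid rearrangement.
- Reduction with i-Bu2AlH (CH2Cl2, −78 °C) would give 4-methylpent-3-enal F6, used crude.
- Corey–Fuchs olefination (CBr4, PPh3, CH2Cl2, 0 °C) would give 1,1-dibromo-5-methylhexa-1,4-diene F7.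
- n-BuLi (2 equiv, THF, −78 °C) would give lithium 5-methylhex-4-en-1-yn-1-ide F8.
- Oxidation of this acetylide with LiOOt-Bu (from t-BuOOH and LiN(SiMe3)2, −78 to 0 °C) would deliver 10, which is silylated with TIPSOTf as in step 5 to give 11.

**Further compounds**

F1 | step 6 | methyl 3-(benzyloxy)-5-[(2-methylbut-3-yn-2-yl)oxy]benzoate | COC(=O)c1cc(OCc2ccccc2)cc(OC(C)(C)C#C)c1
F2 | step 6 | methyl 7-(benzyloxy)-2,2-dimethyl-2H-chromene-5-carboxylate | COC(=O)c1cc(OCc2ccccc2)cc2OC(C)(C)C=Cc12
F3 | step 6 | 7-(benzyloxy)-N-methoxy-N,2,2-trimethyl-2H-chromene-5-carboxamide | CON(C)C(=O)c1cc(OCc2ccccc2)cc2OC(C)(C)C=Cc12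
F4 | step 2 | lithium 4-(benzyloxy)-6-methylidene-6H-pyran-2-olate | [Li+].[O-]C1=CC(OCc2ccccc2)=CC(=C)O1
F5 | step 2 | 4-(benzyloxy)-6-(hydroxymethyl)-2H-pyran-2-one | OCc1cc(OCc2ccccc2)cc(=O)o1
F6 | step 5 | 4-methylpent-3-enal | CC(C)=CCC=O
F7 | step 5 | 1,1-dibromo-5-methylhexa-1,4-diene | CC(C)=CCC=C(Br)Br
F8 | step 5 | lithium 5-methylhex-4-en-1-yn-1-ide | [Li+].[C-]#CCC=C(C)C
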